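## Analysis of the target

The target is a cyclohexanone fused to an oxirane (a 7-oxabicyclo[4.1.0]heptan-2-one). Its ring atoms are numbered here as in carvone: C1 ketone, C2 methyl-bearing epoxide carbon, C3 epoxide CH, C4 CH2, C5 the CH carrying isopropenyl, C6 the CH carrying the acyloxy group. The C6 oxygen is esterified with (E)-4-(tigloyloxy)tiglic acid, an achiral chain with two E-trisubstituted enoates, the inner one also a primary allylic ester. There are four stereocentres (C2, C3, C5, C6): the epoxide oxygen and the C6 oxygen sit on one face of the ring and the C5 isopropenyl group on the other (1S,3R,4R,6S in the bicyclic numbering). The sensitive groups are the α,β-epoxy ketone (acid, nucleophiles, strong base), the α-acyloxy ketone with its enolisable C6–H (epimerisation, acyl shift), the isopropenyl alkene (electrophiles, ene reactions) and the enoate esters (base, nucleophiles). The difficulty is to place three C–O bonds at C2, C3 and C6 on one face, opposite the only substituent that can steer a reagent, without touching the isopropenyl group, and then to acylate a hindered ketol without epimerisation. The strategy rests on one feature: the C3 and C6 oxygens are 1,4 across the ring and cis, and C6, C1, C2 and C3 are exactly the four carbons of the cross-conjugated dienol of (S)-carvone 1, which already holds C5 in the required configuration. One molecule of dioxygen added across C6 and C3 of that diene therefore delivers both oxygens at once, and its O–O bond stores the oxidising equivalent that later makes the C2–O bond.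

## Retrosynthetic reasoning

**Ester at C6.** The C6 O–acyl bond of 20 is cut first, giving the epoxy ketol 9 and the diester acid 19. The side chain has no stereocentre and two enoates that are best made apart from the oxidation chemistry of the ring, so a convergent last-step esterification is the natural cut. The forward step has to acylate a hindered secondary α-ketol without epimerising C6 or opening the oxirane.

**Silyl ether.** Alcohol 9 is traced to its silyl ether 8 (O–Si bond). The silyl group is not an extra protecting group: it is the group that activates the diene and it ends on the C6 oxygen by itself. The forward step is a fluoride-mediated desilylation mild enough for the epoxy ketone.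

**Epoxide and ketone from a peroxide.** In 8 the C2–O bond of the oxirane is cut and the C6 oxygen is reconnected to the C3 oxygen, passing through the syn-diepoxide 7 to the endoperoxide 6. This is chosen because it converts two separate oxidation problems (epoxide face, C6 hydroxyl face) into one: in 6 both oxygens are already on the same face and the C1=C2 bond is an electron-rich silyl enol ether. The forward reaction must cleave O–O, deliver one oxygen to C2 and the other to C1 from the face they occupy, and let the silyloxy oxirane collapse to ketone and C6 silyl ether.

**Key disconnection.** In 6 the C6–O and C3–O bonds are cut in a retro-[4+2] sense, giving the silyl dienol ether 4 and dioxygen 5. No other pair of bonds removes two stereocentres and a ring at once while leading straight to a chiral-pool skeleton. The forward cycloaddition has to occur on the diene and not as an ene reaction, and on the face anti to the C5 isopropenyl group.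

**Dienol ether.** The O–Si bond of 4 is cut to give (S)-carvone 1 and tert-butyldimethylsilyl chloride 2, via the lithium dienolate 3. Kinetic deprotonation must take place at C6 (α′) and not at the γ position, so that the diene is the cross-conjugated one whose termini are C6 and C3.

**Side chain.** Acid 19 is traced to its tert-butyl ester 18, chosen because acidolysis frees the acid without touching the inner allylic tiglate. Ester 18 is cut at the allylic C–O acyl bond into hydroxy ester 16 and tiglic acid 17. The C2=C3 double bond of 16 is cut in a Wittig sense into ylide 13 and glycolaldehyde 15 (supplied as its dimer 14), which sets the E geometry. Ylide 13 comes from tert-butyl 2-bromopropanoate 10 and triphenylphosphine 11 through the phosphonium salt 12.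

## Alternatives that were turned down

**Alternative 1:** The C5–C6 bond would be made last in the ring, by an α-ketol shift. (S)-Limonene A3 would be cut at its ring alkene and re-closed by aldol condensation to a cyclopentene aldehyde, which after deconjugative α-hydroxylation gives the α-hydroxy aldehyde A2. With Al(OiPr)3 in warm toluene the aluminium alkoxide of A2 should push C5 from the carbinol carbon to the formyl carbon and so enlarge the ring to trans-6-hydroxycarvone A1.
- For: the shift is driven by the change from aldehyde to conjugated ketone and from a five- to a six-membered ring. It is reversible, so the C6 hydroxyl can settle trans to isopropenyl under thermodynamic control. It needs neither light nor a peroxide, which makes it the easier route to scale; on that point it is stronger than the chosen route.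
- Against: the carbinol carbon of A2 holds two groups that can migrate, the sp3 carbon C5 and the alkenyl carbon C2, and alkenyl groups are usually the better migrators, so the constitution of the product rests on equilibration. A3 is the less abundant enantiomer of limonene. Several steps are spent rebuilding a six-membered ring that 1 already contains. A1 still lacks the epoxide, which would need a separate nucleophilic epoxidation on a base-sensitive ketol, probably after protection.
- Comparison: the chosen route is weaker on operational safety, but it reaches alcohol 9 in four steps and ties the C3 and C6 oxygens to each other through one cycloaddition instead of setting them in two unrelated steps.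

**Alternative 2:** The ring bond C2–C3 and the oxirane bond C2–O would be formed together from the open-chain chloro keto aldehyde A5. With Cs2CO3 in acetonitrile the enolate of the α-chloro ketone should add to the aldehyde (six-membered ring by aldol addition) and the resulting alkoxide should displace chloride (three-membered ring by intramolecular substitution). The product is the silyl ether A4, which is the same compound as 8.
- For: ring and epoxide arise in one ionic step with a cheap base, no oxidant ever meets the isopropenyl group, the cis ring fusion is automatic, and the product enters the same endgame. On these points it is at least as strong as the chosen route.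
- Against: A5 must be built as an acyclic chain with C5 and C6 set by asymmetric synthesis, which costs far more steps than the one step from 1 to 4. The facial sense of the aldol step relative to C5 and C6, and hence the epoxide face, is decided by a flexible transition state with no clear bias. The chloro ketone also carries an enolisable hydrogen at C6 on its other side, which opens Favorskii rearrangement and C6 epimerisation as competing paths.
- Comparison: the chosen strategy offers instead a rigid bicyclic intermediate in which the two oxygens cannot be other than cis, and a ring taken from the chiral pool.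

**Alternative 3:** The C1–C2 bond would be closed by a Nozaki–Hiyama–Kishi reaction of the open-chain iodo aldehyde A7. CrCl2 with catalytic NiCl2 in DMF should convert the (Z)-alkenyl iodide into an alkenylchromium species that adds to the aldehyde and gives the cyclohexenol A6 as a mixture at C1.
- For: the reaction is highly selective for aldehydes, tolerates the silyl ether and the isopropenyl group, and six-membered closure is dependable. The C1 mixture does not matter because that carbon is oxidised afterwards. In functional-group tolerance it is stronger than a photooxygenation.
- Against: A6 is no more than a protected, reduced form of the carvone skeleton, so an oxidation and a nucleophilic epoxidation are still required after the closure. A7 needs the C5/C6 pair and a geometrically pure (Z)-iodoalkene to be made in the open chain, with an epimerisable α-silyloxy aldehyde. The closure consumes a large excess of a chromium salt.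
- Comparison: it spends most of its length on a ring that 1 supplies, whereas the chosen route places its whole risk in one step that also sets two stereocentres.

Key step: step 2

## Route

**Step 1**
Reactants: 1 (S)-(+)-carvone; 2 tert-butyldimethylsilyl chloride
Product: 4 tert-butyldimethyl{[(3S)-6-methyl-3-(prop-1-en-2-yl)cyclohexa-1,5-dien-1-yl]oxy}silane (cross-conjugated TBS dienol ether of carvone), via lithium dienolate 3 (not isolated)
Conditions: LiN(iPr)2 (LDA), THF, −78 °C; then TBSCl, DMPU, −78 → 0 °C
Reagents that add atoms: tert-butyldimethylsilyl chloride (compound 2), CC(C)(C)[Si](C)(C)Cl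
Why: Kinetic deprotonation of the enone by the hindered amide base occurs at the α′ carbon C6 and gives the cross-conjugated lithium dienolate 3, which is silylated on oxygen by 2 in the presence of DMPU (O-silylation of a ketone enolate). C5 is not involved, so the stereocentre of 1 is carried over unchanged.

**Step 2**
Reactants: 4 TBS dienol ether of carvone; 5 dioxygen
Product: 6 tert-butyldimethyl{[(1R,4S,7R)-5-methyl-7-(prop-1-en-2-yl)-2,3-dioxabicyclo[2.2.2]oct-5-en-6-yl]oxy}silane (endoperoxide bridging carvone C6 and C3 on the face anti to isopropenyl)
Conditions: O2, tetraphenylporphyrin (cat.), visible light, CH2Cl2, −78 °C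
Reagents that add atoms: dioxygen (compound 5), O=O
Why: Photoexcited tetraphenylporphyrin passes its energy to 5, and the singlet oxygen so formed behaves as an electron-poor dienophile that should bond to C6 and C3 of 4 in one concerted step, both new bonds on the same face of a diene that the ring holds in the cisoid geometry. The closest known reaction type is the dye-sensitised photooxygenation of cyclohexa-1,3-dienes and of 2-silyloxy-1,3-dienes to 2,3-dioxabicyclo[2.2.2]oct-5-enes. The six-membered peroxide ring closes by cycloaddition, the C6–O and C3–O bonds forming together, so there is no separate ring-closing event with a selectivity of its own. The new stereocentres C3 and C6 are set together: their cis relation follows from the suprafacial addition, and their absolute sense from the C5 stereocentre, whose isopropenyl group flanks the C6 terminus and should direct oxygen to the opposite face. The step needs chemoselectivity for [4+2] addition over ene-type oxygenation of the enol ether and of the isopropenyl group, which the fixed cisoid geometry, the raised HOMO of the silyloxy diene and the low temperature should secure. It also needs facial selectivity, for which only the single allylic substituent at C5 is available; oxygen is a small reagent, so the preference may be moderate, and any adduct of the syn face would be removed after step 3. The product is kept cold, freed of oxygen with argon and taken on at once.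

**Step 3**
Reactants: 6 endoperoxide
Product: 8 (1S,3R,4R,6S)-3-[(tert-butyldimethylsilyl)oxy]-1-methyl-4-(prop-1-en-2-yl)-7-oxabicyclo[4.1.0]heptan-2-one, via syn-diepoxide 7 (not isolated)
Conditions: Co(TPP) (cobalt tetraphenylporphyrin, 5 mol %), CH2Cl2, −20 °C → rt
Reagents that add atoms: none
Why: This is the Co(TPP)-catalysed isomerisation of a bicyclic 1,4-endoperoxide to a syn-diepoxide: divalent cobalt cleaves the O–O bond by single-electron transfer and the two oxygens close onto C2 and C1 of the former C1=C2 bond from the face they already occupy, which sets C2 (a cis-fused oxirane can form only on the peroxide face) and leaves C3 and C6 untouched. The C1–C6 silyloxy oxirane of 7 should then open at C1 and pass the silyl group to the C6 oxygen, as in the second stage of a Rubottom oxidation, giving the ketone and the C6 silyl ether with retention at C6. Any syn-face adduct carried over from step 2 is separated here by chromatography.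

**Step 4**
Reactants: 8 silyloxy epoxy ketone
Product: 9 (1S,3R,4R,6S)-3-hydroxy-1-methyl-4-(prop-1-en-2-yl)-7-oxabicyclo[4.1.0]heptan-2-one
Conditions: HF·pyridine, pyridine, THF, 0 °C → rt
Reagents that add atoms: none
Why: Fluoride-mediated cleavage of the silyl ether, driven by Si–F bond formation; the α-keto silyl ether is activated toward fluoride. Excess pyridine buffers the medium so that the oxirane is not opened, and no base strong enough to enolise toward C6 is present, so the C6 configuration is kept.

**Step 5**
Reactants: 10 tert-butyl 2-bromopropanoate (racemic); 11 triphenylphosphine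
Product: 13 tert-butyl 2-(triphenyl-λ5-phosphanylidene)propanoate, via phosphonium bromide 12 (not isolated)
Conditions: PPh3, toluene, 80 °C; then aq. NaOH, CH2Cl2, 0 °C
Reagents that add atoms: triphenylphosphine (compound 11), c1ccc(cc1)P(c1ccccc1)c1ccccc1
Why: SN2 quaternisation of the phosphine by the α-bromo ester, then deprotonation of the acidic α-CH of salt 12 to the ester-stabilised ylide. The stereocentre of 10 disappears in the ylide, so racemic 10 suffices.

**Step 6**
Reactants: 13 stabilised ylide; 14 glycolaldehyde dimer (2,5-dihydroxy-1,4-dioxane)
Product: 16 tert-butyl (2E)-4-hydroxy-2-methylbut-2-enoate, via glycolaldehyde 15 (not isolated)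
Conditions: CH2Cl2, reflux
Reagents that add atoms: none
Why: Wittig olefination: the dimer 14 dissociates to the free aldehyde 15, which is trapped by the ylide. α-Substituted ester-stabilised ylides should give the E-trisubstituted enoate, and the free hydroxyl is tolerated.

**Step 7**
Reactants: 16 hydroxy ester; 17 tiglic acid
Product: 18 tert-butyl (2E)-2-methyl-4-{[(2E)-2-methylbut-2-enoyl]oxy}but-2-enoate
Conditions: DCC, DMAP (cat.), CH2Cl2, 0 °C → rt
Reagents that add atoms: none
Why: Steglich esterification of an unhindered primary allylic alcohol. Tiglic acid is the thermodynamically favoured E isomer, so the nucleophilic catalyst cannot erode its geometry.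

**Step 8**
Reactants: 18 tert-butyl diester
Product: 19 (2E)-2-methyl-4-{[(2E)-2-methylbut-2-enoyl]oxy}but-2-enoic acid
Conditions: TFA, CH2Cl2, 0 °C → rt
Reagents that add atoms: none
Why: Acidolysis of the tert-butyl ester by loss of the tert-butyl cation as 2-methylpropene. The primary allylic tiglate does not ionise, because its allyl cation would be conjugated to a carboxyl group, and both E alkenes are untouched.

**Step 9**
Reactants: 9 epoxy ketol; 19 diester acid
Product: 20 (1S,3R,4R,6S)-1-methyl-2-oxo-4-(prop-1-en-2-yl)-7-oxabicyclo[4.1.0]heptan-3-yl (2E)-2-methyl-4-{[(2E)-2-methylbut-2-enoyl]oxy}but-2-enoate (the target)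
Conditions: DCC, DMAP (cat.), CH2Cl2, 0 °C → rt
Reagents that add atoms: none
Why: Steglich esterification of the secondary C6 alcohol. No bond to C6 is made or broken, so its configuration is retained, and the nearly neutral medium with only catalytic DMAP at low temperature should spare the epoxy ketone and the C6–H.

## Compound list

1 | (S)-(+)-carvone | C=C(C)[C@H]1CC=C(C)C(=O)C1 | starting material
2 | tert-butyldimethylsilyl chloride | CC(C)(C)[Si](C)(C)Cl | starting material
3 | lithium dienolate of (S)-carvone, deprotonated at C6 (formed in the flask) | C=C(C)[C@H]1CC=C(C)C([O-])=C1.[Li+] | intermediate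
4 | tert-butyldimethyl{[(3S)-6-methyl-3-(prop-1-en-2-yl)cyclohexa-1,5-dien-1-yl]oxy}silane | C=C(C)[C@H]1CC=C(C)C(O[Si](C)(C)C(C)(C)C)=C1 | intermediate
5 | dioxygen | O=O | starting material
6 | tert-butyldimethyl{[(1R,4S,7R)-5-methyl-7-(prop-1-en-2-yl)-2,3-dioxabicyclo[2.2.2]oct-5-en-6-yl]oxy}silane | C=C(C)[C@H]1C[C@@H]2OO[C@H]1C(O[Si](C)(C)C(C)(C)C)=C2C | intermediate
7 | syn-diepoxide: oxirane across C2–C3 and silyloxy oxirane across C1–C6, both oxygens anti to isopropenyl (formed in the flask) | C=C(C)[C@H]1C[C@@H]2O[C@]2(C)[C@]3(O[Si](C)(C)C(C)(C)C)O[C@H]13 | intermediate
8 | (1S,3R,4R,6S)-3-[(tert-butyldimethylsilyl)oxy]-1-methyl-4-(prop-1-en-2-yl)-7-oxabicyclo[4.1.0]heptan-2-one | C=C(C)[C@H]1C[C@@H]2O[C@]2(C)C(=O)[C@@H]1O[Si](C)(C)C(C)(C)C | intermediate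
9 | (1S,3R,4R,6S)-3-hydroxy-1-methyl-4-(prop-1-en-2-yl)-7-oxabicyclo[4.1.0]heptan-2-one | C=C(C)[C@H]1C[C@@H]2O[C@]2(C)C(=O)[C@@H]1O | intermediate
10 | tert-butyl 2-bromopropanoate (racemic) | CC(Br)C(=O)OC(C)(C)C | starting material
11 | triphenylphosphine | c1ccc(cc1)P(c1ccccc1)c1ccccc1 | starting material
12 | [1-(tert-butoxy)-1-oxopropan-2-yl]triphenylphosphonium bromide (formed in the flask) | CC(C(=O)OC(C)(C)C)[P+](c1ccccc1)(c1ccccc1)c1ccccc1.[Br-] | intermediate
13 | tert-butyl 2-(triphenyl-λ5-phosphanylidene)propanoate | CC(C(=O)OC(C)(C)C)=P(c1ccccc1)(c1ccccc1)c1ccccc1 | intermediate
14 | glycolaldehyde dimer (2,5-dihydroxy-1,4-dioxane) | OC1COC(O)CO1 | starting material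
15 | glycolaldehyde (formed in the flask) | OCC=O | intermediate
16 | tert-butyl (2E)-4-hydroxy-2-methylbut-2-enoate | CC(C)(C)OC(=O)/C(C)=C/CO | intermediate
17 | tiglic acid, (2E)-2-methylbut-2-enoic acid | C/C=C(\C)C(=O)O | starting material
18 | tert-butyl (2E)-2-methyl-4-{[(2E)-2-methylbut-2-enoyl]oxy}but-2-enoate | C/C=C(\C)C(=O)OC/C=C(\C)C(=O)OC(C)(C)C | intermediate
19 | (2E)-2-methyl-4-{[(2E)-2-methylbut-2-enoyl]oxy}but-2-enoic acid | C/C=C(\C)C(=O)OC/C=C(\C)C(=O)O | intermediate
20 | (1S,3R,4R,6S)-1-methyl-2-oxo-4-(prop-1-en-2-yl)-7-oxabicyclo[4.1.0]heptan-3-yl (2E)-2-methyl-4-{[(2E)-2-methylbut-2-enoyl]oxy}but-2-enoate | C=C(C)[C@H]1C[C@@H]2O[C@]2(C)C(=O)[C@@H]1OC(=O)/C(C)=C/COC(=O)/C(C)=C/C | target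

## Step count and least certain steps

Total step count: 9. Longest linear sequence: 5 steps (steps 1, 2, 3, 4 and 9 from 1; the acid branch, steps 5 to 8 and then 9, is equally long).

**Step 2 (key step).** Three processes threaten it:
- ene-type oxygenation instead of cycloaddition, either silyl transfer to the peroxy oxygen at the enol ether or hydrogen abstraction at the isopropenyl group, because singlet oxygen attacks enol ethers in several modes;
- insufficient facial discrimination, because a small dienophile meets only one allylic substituent;
- thermal decomposition of the labile endoperoxide before it is used.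

Fallback, from 4 and back at 8: Rubottom oxidation of 4 (mCPBA, NaHCO3, CH2Cl2, −20 °C) epoxidises the C6=C1 enol ether bond anti to isopropenyl, and the silyloxy oxirane collapses with silyl shift to trans-6-(tert-butyldimethylsilyloxy)carvone F1. Weitz–Scheffer epoxidation of the enone (H2O2, NaOH, MeOH, 0 °C) then adds hydroperoxide to C3 anti to the C5 substituent, the sense that nucleophilic epoxidation of carvone itself follows, and gives 8. This gives up the single-reagent installation of both oxygens but keeps the starting material and the endgame.

**Step 3.** After the single-electron cleavage of the O–O bond, the oxygen-centred radical at C6 may fragment the C5–C6 bond (β-scission toward an allylic radical at C5) or abstract hydrogen instead of closing onto the enol ether, which would destroy the ring. Loss of the silyl group in place of its shift would be harmless, since it leads to 9 directly.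

Fallback, from 6 and back at 8: the peroxide is reduced in a two-electron manner with thiourea in methanol to the cis-3,6-dihydroxy silyl enol ether F2, so that no oxygen radical is formed. Mild aqueous acid (oxalic acid, THF/H2O) hydrolyses the enol ether and eliminates the C3 hydroxyl to give trans-6-hydroxycarvone F3 (the same compound as A1). Silylation (TBSCl, imidazole, DMF) gives trans-6-(tert-butyldimethylsilyloxy)carvone F1, and the Weitz–Scheffer epoxidation described above leads to 8.

**Step 9.** The activated form of 19 is a hindered α-methyl enoyl donor and the C6 alcohol is flanked by a ketone and a branched carbon. Slow acylation would allow O-to-N acyl shift of the activated acid and, on long exposure to DMAP, epimerisation at C6.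

Fallback, from 16 and 9 and back at 20, with the side chain attached in two stages: Appel bromination of 16 (CBr4, PPh3, CH2Cl2) gives tert-butyl (2E)-4-bromo-2-methylbut-2-enoate F7, and TFA frees (2E)-4-bromo-2-methylbut-2-enoic acid F8. Oxalyl chloride with catalytic DMF gives (2E)-4-bromo-2-methylbut-2-enoyl chloride F9. This small, reactive chloride acylates 9 (2,6-lutidine, CH2Cl2, 0 °C) without a nucleophilic catalyst to give the C6 (2E)-4-bromo-2-methylbut-2-enoate of the epoxy ketone core F10. Displacement of the primary allylic bromide by the cesium salt of 17 (Cs2CO3, DMF, rt) then forms the outer ester by carboxylate alkylation and gives 20.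

**Step 4.** The oxirane may be opened by hydrogen fluoride, or, with a more basic fluoride source, the freed ketol may epimerise or rearrange.

Fallback, from 1 and back at 9: steps 1 to 3 are run with chlorotriethylsilane in place of 2, giving the triethylsilyl dienol ether of carvone F4, the triethylsilyloxy endoperoxide F5 and the triethylsilyl ether of the epoxy ketone F6. The more labile silyl ether is then removed without fluoride (AcOH/THF/H2O, rt) to give 9.

## Further compounds

F1 | step 2 | (5R,6R)-6-[(tert-butyldimethylsilyl)oxy]-2-methyl-5-(prop-1-en-2-yl)cyclohex-2-en-1-one (trans-6-(tert-butyldimethylsilyloxy)carvone) | C=C(C)[C@H]1CC=C(C)C(=O)[C@@H]1O[Si](C)(C)C(C)(C)C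
F2 | step 3 | cis-3,6-dihydroxy silyl enol ether: 1-[(tert-butyldimethylsilyl)oxy]-2-methyl-5-(prop-1-en-2-yl)cyclohex-1-ene-3,6-diol (carvone numbering), both hydroxyls anti to isopropenyl | C=C(C)[C@H]1C[C@H](O)C(C)=C(O[Si](C)(C)C(C)(C)C)[C@@H]1O
F3 | step 3 | (5R,6R)-6-hydroxy-2-methyl-5-(prop-1-en-2-yl)cyclohex-2-en-1-one (trans-6-hydroxycarvone) | C=C(C)[C@H]1CC=C(C)C(=O)[C@@H]1O
F4 | step 4 | triethyl{[(3S)-6-methyl-3-(prop-1-en-2-yl)cyclohexa-1,5-dien-1-yl]oxy}silane | C=C(C)[C@H]1CC=C(C)C(O[Si](CC)(CC)CC)=C1
F5 | step 4 | triethyl{[(1R,4S,7R)-5-methyl-7-(prop-1-en-2-yl)-2,3-dioxabicyclo[2.2.2]oct-5-en-6-yl]oxy}silane | C=C(C)[C@H]1C[C@@H]2OO[C@H]1C(O[Si](CC)(CC)CC)=C2C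
F6 | step 4 | (1S,3R,4R,6S)-1-methyl-4-(prop-1-en-2-yl)-3-[(triethylsilyl)oxy]-7-oxabicyclo[4.1.0]heptan-2-one | C=C(C)[C@H]1C[C@@H]2O[C@]2(C)C(=O)[C@@H]1O[Si](CC)(CC)CC
F7 | step 9 | tert-butyl (2E)-4-bromo-2-methylbut-2-enoate | CC(C)(C)OC(=O)/C(C)=C/CBr
F8 | step 9 | (2E)-4-bromo-2-methylbut-2-enoic acid | OC(=O)/C(C)=C/CBr
F9 | step 9 | (2E)-4-bromo-2-methylbut-2-enoyl chloride | ClC(=O)/C(C)=C/CBr
F10 | step 9 | (1S,3R,4R,6S)-1-methyl-2-oxo-4-(prop-1-en-2-yl)-7-oxabicyclo[4.1.0]heptan-3-yl (2E)-4-bromo-2-methylbut-2-enoate | C=C(C)[C@H]1C[C@@H]2O[C@]2(C)C(=O)[C@@H]1OC(=O)/C(C)=C/CBr
A1 | alternative 1 | (5R,6R)-6-hydroxy-2-methyl-5-(prop-1-en-2-yl)cyclohex-2-en-1-one (trans-6-hydroxycarvone) | C=C(C)[C@H]1CC=C(C)C(=O)[C@@H]1O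
A2 | alternative 1 | 1-hydroxy-2-methyl-5-(prop-1-en-2-yl)cyclopent-2-ene-1-carbaldehyde (C5 as in the target, carbinol carbon unassigned) | C=C(C)[C@H]1CC=C(C)C1(O)C=O
A3 | alternative 1 | (S)-limonene | C=C(C)[C@H]1CCC(C)=CC1
A4 | alternative 2 | (1S,3R,4R,6S)-3-[(tert-butyldimethylsilyl)oxy]-1-methyl-4-(prop-1-en-2-yl)-7-oxabicyclo[4.1.0]heptan-2-one (identical with 8) | C=C(C)[C@H]1C[C@@H]2O[C@]2(C)C(=O)[C@@H]1O[Si](C)(C)C(C)(C)C
A5 | alternative 2 | 4-[(tert-butyldimethylsilyl)oxy]-6-chloro-5-oxo-3-(prop-1-en-2-yl)heptanal (C3 and C4 as C5 and C6 of the target, chloride carbon unassigned) | C=C(C)[C@@H](CC=O)[C@@H](O[Si](C)(C)C(C)(C)C)C(=O)C(C)Cl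
A6 | alternative 3 | 6-[(tert-butyldimethylsilyl)oxy]-2-methyl-5-(prop-1-en-2-yl)cyclohex-2-en-1-ol (C5 and C6 trans, C1 epimers) | C=C(C)[C@H]1CC=C(C)C(O)[C@@H]1O[Si](C)(C)C(C)(C)C
A7 | alternative 3 | (5Z)-2-[(tert-butyldimethylsilyl)oxy]-6-iodo-3-(prop-1-en-2-yl)hept-5-enal (C2 and C3 as C6 and C5 of the target) | C=C(C)[C@@H](C/C=C(/C)I)[C@@H](O[Si](C)(C)C(C)(C)C)C=O
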